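**Retrosynthetic overview**

- Feature: the 1,2-dioxolane ring (O1, O2, C3, C4, C5) has two quaternary peroxide carbons, C3 (CH3 and CH2CO2H) and C5 (CH3 and the CH2 that starts the C15 chain). Cutting the exocyclic C3–CH2 and C5–CH2 bonds leaves trans-3,5-dimethyl-1,2-dioxolane, which is C2-symmetric and maps atom for atom onto (2S,4S)-pentane-2,4-diol.
- Key disconnection: both C–CH2 bonds are made by two retentive carbene C–H insertions into the tertiary C–H bonds of (3R,5R)-3,5-dimethyl-1,2-dioxolane, each consuming one molecule of ethyl diazoacetate. The resulting diester is C2-symmetric, so its two arms are homotopic.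
- Ring order: the dioxolane is the only ring. It is closed first, by double SN2 of H2O2 on the bis-mesylate (two inversions), and is carried unchanged to the end.
- Side chain: mono-saponification, acid to alcohol to aldehyde, Wittig extension and diimide saturation, then C7'=C8' by Horner–Wadsworth–Emmons olefination with a (2E,5Z)-octadienylphosphonate made from cis-hex-3-en-1-ol, and final ester hydrolysis.

Key step: step 3

Remarks: side-chain carbons are numbered C1' to C15' outward from the ring. The CIP descriptor at the ring carbon carrying the growing arm alternates between R and S only because substituent priorities change; no bond at C3 or C5 is made or broken after step 3. Low-molecular-weight peroxides are handled only in dilute solution behind a shield.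

**Route**

Step 1
Reactants: 1 (2S,4S)-pentane-2,4-diol
Product: 2 (2S,4S)-pentane-2,4-diyl dimethanesulfonate
Conditions: MsCl (2.4 equiv), Et3N, CH2Cl2, 0 °C
Reagents that add atoms: methanesulfonyl chloride, CS(=O)(=O)Cl
Why: Mesylation takes place at oxygen, once at each hydroxyl group, so neither C–O bond is touched and the (S,S) configuration is carried into the two leaving groups.

Step 2
Reactants: 2 (2S,4S)-pentane-2,4-diyl dimethanesulfonate; 3 hydrogen peroxide
Product: 5 (3R,5R)-3,5-dimethyl-1,2-dioxolane, via hydroperoxy mesylate 4 (not isolated)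
Conditions: 50% aq. H2O2 (excess), KOH (2.2 equiv), MeOH, 0 °C to rt; extracted into CH2Cl2, washed free of MeOH and H2O2, dried (MgSO4, 4 Å sieves), kept as a titrated CH2Cl2 solution
Reagents that add atoms: none
Why: Hydroperoxide anion displaces the first secondary mesylate by SN2 (alkylation of H2O2 by an alkyl sulfonate) and the peroxide anion of 4 then closes the ring by 5-exo-tet SN2 on the second, so two inversions turn the (S,S) centres into the (R,R) centres of the trans-dioxolane, while the excess of H2O2 holds the basicity at that of HOO− and limits Kornblum–DeLaMare cleavage.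

Step 3
Reactants: 5 (3R,5R)-3,5-dimethyl-1,2-dioxolane; 6 ethyl diazoacetate
Product: 8 diethyl 2,2'-[(3R,5R)-3,5-dimethyl-1,2-dioxolane-3,5-diyl]diacetate, via monoester 7 (not isolated)
Conditions: Cu[HB(3,4,5-tribromopyrazol-1-yl)3](NCMe) (5 mol%), 6 (5 equiv in all, syringe pump over 12 h), 5 as limiting reagent in CH2Cl2, rt
Reagents that add atoms: ethyl diazoacetate (second molecule of 6), CCOC(=O)C=[N+]=[N-]
Why: Proposed new method: two molecules of 6 are consumed, each losing N2 at the monovalent copper centre to give an electrophilic carbene that should insert, through a concerted three-centre transition state with hydride-transfer character, first into one tertiary C–H bond alpha to a peroxide oxygen of 5 (giving 7) and then into the C2-related one, which makes the C3–CH2 and C5–CH2 bonds. The closest known reaction type is the insertion of ethyl diazoacetate carbenes, generated with Cu[HB(pz)3] or Ag[HB(pz)3] complexes (pz = substituted pyrazol-1-yl) or with Rh2(O2CR)4, into C–H bonds alpha to ether oxygen and into tertiary alkane C–H bonds. No ring is closed; the dioxolane is carried through intact. Both quaternary stereocentres (C3 and C5) arise with retention, because the carbene carbon enters on the face the hydrogen leaves, so they are decided by the configuration fixed by the two inversions of step 2. The step needs site selectivity for the two homotopic alpha-peroxy C–H bonds over the ring CH2 and the methyl C–H bonds, which the adjacent oxygen lone pairs secure by stabilising positive charge only at C3 and C5. It also needs chemoselectivity for C–H insertion over attack at peroxide oxygen (ylide formation, O–O cleavage) and over carbene dimerisation, for which the bulky, strongly electrophilic scorpionate carbene and the slow addition of 6 are chosen.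

Step 4
Reactants: 8 diethyl 2,2'-[(3R,5R)-3,5-dimethyl-1,2-dioxolane-3,5-diyl]diacetate
Product: 9 2-[(3R,5R)-5-(2-ethoxy-2-oxoethyl)-3,5-dimethyl-1,2-dioxolan-3-yl]acetic acid
Conditions: LiOH·H2O (1.0 equiv), THF/H2O, 0 °C; then 1 M HCl to pH 3; recovered 8 recycled
Reagents that add atoms: lithium hydroxide, [Li+].[OH-]
Why: Partial saponification with one equivalent of hydroxide at 0 °C should stop largely at the half-ester because the carboxylate slows the second hydrolysis, and since the two arms of C2-symmetric 8 are homotopic either hydrolysis gives the same compound without involving the stereocentres.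

Step 5
Reactants: 9 2-[(3R,5R)-5-(2-ethoxy-2-oxoethyl)-3,5-dimethyl-1,2-dioxolan-3-yl]acetic acid
Product: 11 ethyl 2-[(3R,5S)-5-(2-hydroxyethyl)-3,5-dimethyl-1,2-dioxolan-3-yl]acetate, via mixed anhydride 10 (not isolated)
Conditions: i-BuOCOCl, N-methylmorpholine, THF, −15 °C; then NaBH4, H2O, 0 °C
Reagents that add atoms: none
Why: Mixed carbonic anhydride activation followed by NaBH4 reduction converts only the free acid into the primary alcohol, since the ethyl ester and the dialkyl peroxide are inert to NaBH4 at 0 °C.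

Step 6
Reactants: 11 ethyl 2-[(3R,5S)-5-(2-hydroxyethyl)-3,5-dimethyl-1,2-dioxolan-3-yl]acetate
Product: 12 ethyl 2-[(3R,5R)-3,5-dimethyl-5-(2-oxoethyl)-1,2-dioxolan-3-yl]acetate
Conditions: Dess–Martin periodinane, NaHCO3, CH2Cl2, 0 °C to rt; used at once
Reagents that add atoms: none
Why: Dess–Martin oxidation is neutral and non-reducing, so the alcohol is taken to the aldehyde without touching the O–O bond and without exposing the enolisable beta-peroxy aldehyde to base.

Step 7
Reactants: 13 2-(4-bromobutyl)-1,3-dioxolane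
Product: 14 [4-(1,3-dioxolan-2-yl)butyl]triphenylphosphonium bromide
Conditions: PPh3, MeCN, reflux
Reagents that add atoms: triphenylphosphine, c1ccc(cc1)P(c1ccccc1)c1ccccc1
Why: SN2 quaternisation of triphenylphosphine by the primary bromide gives the Wittig salt under neutral conditions that leave the acetal intact.

Step 8
Reactants: 12 ethyl 2-[(3R,5R)-3,5-dimethyl-5-(2-oxoethyl)-1,2-dioxolan-3-yl]acetate; 14 [4-(1,3-dioxolan-2-yl)butyl]triphenylphosphonium bromide
Product: 16 ethyl 2-[(3R,5S)-5-[(2Z)-6-(1,3-dioxolan-2-yl)hex-2-en-1-yl]-3,5-dimethyl-1,2-dioxolan-3-yl]acetate, via phosphorus ylide 15 (not isolated)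
Conditions: 14 (1.3 equiv), NaN(SiMe3)2 (1.2 equiv), THF, −78 °C; then 12, −78 °C to 0 °C
Reagents that add atoms: none
Why: Wittig olefination with a preformed non-stabilised ylide at −78 °C should add to the aldehyde faster than it deprotonates it and give mainly the Z-alkene by kinetic oxaphosphetane formation, the geometry being irrelevant because the alkene is saturated in step 9.

Step 9
Reactants: 16 ethyl 2-[(3R,5S)-5-[(2Z)-6-(1,3-dioxolan-2-yl)hex-2-en-1-yl]-3,5-dimethyl-1,2-dioxolan-3-yl]acetate
Product: 17 ethyl 2-[(3R,5S)-5-[6-(1,3-dioxolan-2-yl)hexyl]-3,5-dimethyl-1,2-dioxolan-3-yl]acetate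
Conditions: KO2CN=NCO2K (excess), AcOH (slow addition), CH2Cl2/MeOH, 0 °C to rt
Reagents that add atoms: none
Why: Diimide reduction delivers H2 to the disubstituted C=C bond by concerted syn transfer and, unlike catalytic hydrogenation or low-valent metal reagents, leaves the O–O bond, the ester and the acetal alone.

Step 10
Reactants: 17 ethyl 2-[(3R,5S)-5-[6-(1,3-dioxolan-2-yl)hexyl]-3,5-dimethyl-1,2-dioxolan-3-yl]acetate
Product: 18 ethyl 2-[(3R,5S)-3,5-dimethyl-5-(7-oxoheptyl)-1,2-dioxolan-3-yl]acetate
Conditions: 2 M aq. HCl, THF, rt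
Reagents that add atoms: water, O
Why: Acid-catalysed acetal hydrolysis frees the aldehyde, while the di-tertiary dialkyl peroxide and the ethyl ester are stable to dilute aqueous acid at room temperature.

Step 11
Reactants: 19 cis-hex-3-en-1-ol
Product: 21 ethyl (2E,5Z)-octa-2,5-dienoate, via (Z)-hex-3-enal 20 (not isolated)
Conditions: Dess–Martin periodinane, NaHCO3, CH2Cl2, 0 °C; then Ph3P=CHCO2Et (2.5 equiv), 0 °C to rt
Reagents that add atoms: ethyl (triphenylphosphoranylidene)acetate, CCOC(=O)C=P(c1ccccc1)(c1ccccc1)c1ccccc1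
Why: One-pot Dess–Martin oxidation and Wittig olefination with a stabilised ylide traps the isomerisation-prone beta,gamma-unsaturated aldehyde 20 as it forms and gives the E-enoate by the usual thermodynamic control of stabilised ylides, the Z-alkene of 19 being carried through unchanged.

Step 12
Reactants: 21 ethyl (2E,5Z)-octa-2,5-dienoate
Product: 22 (2E,5Z)-octa-2,5-dien-1-ol
Conditions: i-Bu2AlH (2.2 equiv), CH2Cl2, −78 °C; aq. potassium sodium tartrate (KNaC4H4O6) work-up
Reagents that add atoms: none
Why: Reduction of the conjugated ester by 1,2-hydride delivery from i-Bu2AlH gives the allylic alcohol without affecting either C=C bond.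

Step 13
Reactants: 22 (2E,5Z)-octa-2,5-dien-1-ol
Product: 23 (2E,5Z)-1-bromoocta-2,5-diene
Conditions: CBr4, PPh3, CH2Cl2, 0 °C
Reagents that add atoms: carbon tetrabromide, BrC(Br)(Br)Br
Why: Appel bromination converts the primary allylic alcohol into the bromide by SN2 displacement of the oxyphosphonium intermediate under neutral, cold conditions that leave the olefin positions and geometries unchanged.

Step 14
Reactants: 23 (2E,5Z)-1-bromoocta-2,5-diene
Product: 24 diethyl [(2E,5Z)-octa-2,5-dien-1-yl]phosphonate
Conditions: P(OEt)3, neat, 110 °C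
Reagents that add atoms: triethyl phosphite, CCOP(OCC)OCC
Why: Michaelis–Arbuzov reaction of the primary allylic bromide with triethyl phosphite should give the unrearranged allylic phosphonate with both olefin geometries intact.

Step 15
Reactants: 18 ethyl 2-[(3R,5S)-3,5-dimethyl-5-(7-oxoheptyl)-1,2-dioxolan-3-yl]acetate; 24 diethyl [(2E,5Z)-octa-2,5-dien-1-yl]phosphonate
Product: 26 ethyl 2-[(3R,5S)-3,5-dimethyl-5-[(7E,9E,12Z)-pentadeca-7,9,12-trien-1-yl]-1,2-dioxolan-3-yl]acetate, via lithiated phosphonate 25 (not isolated)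
Conditions: 24 (1.3 equiv), LiN(SiMe3)2 (1.25 equiv), THF, −78 °C; then 18, −78 °C to rt
Reagents that add atoms: none
Why: Horner–Wadsworth–Emmons olefination of aldehyde 18 with the lithiated allylic phosphonate, which reacts at its alpha-carbon, should form the C7'=C8' bond with E geometry through the reversible, thermodynamically controlled adduct and so complete the (7E,9E,12Z)-triene, the preformed anion adding to the aldehyde much faster than it deprotonates the ester.

Step 16
Reactants: 26 ethyl 2-[(3R,5S)-3,5-dimethyl-5-[(7E,9E,12Z)-pentadeca-7,9,12-trien-1-yl]-1,2-dioxolan-3-yl]acetate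
Product: 27 2-[(3R,5S)-3,5-dimethyl-5-[(7E,9E,12Z)-pentadeca-7,9,12-trien-1-yl]-1,2-dioxolan-3-yl]acetic acid
Conditions: LiOH·H2O, degassed THF/H2O, 0 °C to rt; then 1 M HCl to pH 3–4 at 0 °C
Reagents that add atoms: lithium hydroxide, [Li+].[OH-]
Why: Saponification of the ethyl ester, a transformation established for 1,2-dioxolane-3-acetates, should give the acid without opening the ring, disturbing the quaternary centres or moving the skipped double bonds.

**Compound list**

1 | (2S,4S)-pentane-2,4-diol | C[C@H](O)C[C@H](C)O | starting material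
2 | (2S,4S)-pentane-2,4-diyl dimethanesulfonate | C[C@H](OS(C)(=O)=O)C[C@H](C)OS(C)(=O)=O | intermediate
3 | hydrogen peroxide | OO | starting material
4 | (2S,4R)-4-hydroperoxypentan-2-yl methanesulfonate | C[C@H](OS(C)(=O)=O)C[C@@H](C)OO | intermediate
5 | (3R,5R)-3,5-dimethyl-1,2-dioxolane | C[C@@H]1C[C@@H](C)OO1 | intermediate
6 | ethyl diazoacetate | CCOC(=O)C=[N+]=[N-] | starting material
7 | ethyl 2-[(3R,5R)-3,5-dimethyl-1,2-dioxolan-3-yl]acetate | CCOC(=O)C[C@@]1(C)C[C@@H](C)OO1 | intermediate
8 | diethyl 2,2'-[(3R,5R)-3,5-dimethyl-1,2-dioxolane-3,5-diyl]diacetate | CCOC(=O)C[C@@]1(C)C[C@](C)(CC(=O)OCC)OO1 | intermediate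
9 | 2-[(3R,5R)-5-(2-ethoxy-2-oxoethyl)-3,5-dimethyl-1,2-dioxolan-3-yl]acetic acid | OC(=O)C[C@@]1(C)C[C@](C)(CC(=O)OCC)OO1 | intermediate
10 | isobutyl carbonic anhydride of 9 | CC(C)COC(=O)OC(=O)C[C@@]1(C)C[C@](C)(CC(=O)OCC)OO1 | intermediate
11 | ethyl 2-[(3R,5S)-5-(2-hydroxyethyl)-3,5-dimethyl-1,2-dioxolan-3-yl]acetate | OCC[C@@]1(C)C[C@](C)(CC(=O)OCC)OO1 | intermediate
12 | ethyl 2-[(3R,5R)-3,5-dimethyl-5-(2-oxoethyl)-1,2-dioxolan-3-yl]acetate | O=CC[C@@]1(C)C[C@](C)(CC(=O)OCC)OO1 | intermediate
13 | 2-(4-bromobutyl)-1,3-dioxolane | BrCCCCC1OCCO1 | starting material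
14 | [4-(1,3-dioxolan-2-yl)butyl]triphenylphosphonium bromide | [Br-].C1COC(O1)CCCC[P+](c1ccccc1)(c1ccccc1)c1ccccc1 | intermediate
15 | [4-(1,3-dioxolan-2-yl)butylidene]triphenylphosphorane | C1COC(O1)CCCC=P(c1ccccc1)(c1ccccc1)c1ccccc1 | intermediate
16 | ethyl 2-[(3R,5S)-5-[(2Z)-6-(1,3-dioxolan-2-yl)hex-2-en-1-yl]-3,5-dimethyl-1,2-dioxolan-3-yl]acetate | C1COC(O1)CCC/C=C\C[C@@]2(C)C[C@](C)(CC(=O)OCC)OO2 | intermediate
17 | ethyl 2-[(3R,5S)-5-[6-(1,3-dioxolan-2-yl)hexyl]-3,5-dimethyl-1,2-dioxolan-3-yl]acetate | C1COC(O1)CCCCCC[C@@]2(C)C[C@](C)(CC(=O)OCC)OO2 | intermediate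
18 | ethyl 2-[(3R,5S)-3,5-dimethyl-5-(7-oxoheptyl)-1,2-dioxolan-3-yl]acetate | O=CCCCCCC[C@@]1(C)C[C@](C)(CC(=O)OCC)OO1 | intermediate
19 | cis-hex-3-en-1-ol | CC/C=C\CCO | starting material
20 | (Z)-hex-3-enal | CC/C=C\CC=O | intermediate
21 | ethyl (2E,5Z)-octa-2,5-dienoate | CC/C=C\C/C=C/C(=O)OCC | intermediate
22 | (2E,5Z)-octa-2,5-dien-1-ol | CC/C=C\C/C=C/CO | intermediate
23 | (2E,5Z)-1-bromoocta-2,5-diene | CC/C=C\C/C=C/CBr | intermediate
24 | diethyl [(2E,5Z)-octa-2,5-dien-1-yl]phosphonate | CC/C=C\C/C=C/CP(=O)(OCC)OCC | intermediate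
25 | lithium (2E,5Z)-1-(diethoxyphosphoryl)octa-2,5-dien-1-ide | [Li+].CC/C=C\C/C=C/[CH-]P(=O)(OCC)OCC | intermediate
26 | ethyl 2-[(3R,5S)-3,5-dimethyl-5-[(7E,9E,12Z)-pentadeca-7,9,12-trien-1-yl]-1,2-dioxolan-3-yl]acetate | CC/C=C\C/C=C/C=C/CCCCCC[C@@]1(C)C[C@](C)(CC(=O)OCC)OO1 | intermediate
27 | 2-[(3R,5S)-3,5-dimethyl-5-[(7E,9E,12Z)-pentadeca-7,9,12-trien-1-yl]-1,2-dioxolan-3-yl]acetic acid | CC/C=C\C/C=C/C=C/CCCCCC[C@@]1(C)C[C@](C)(CC(=O)O)OO1 | target

**Step count and risks**

Total step count: 16. Longest linear sequence: 11 steps from 1 (steps 1–6, 8–10, 15, 16).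

Steps most likely to fail:

1. Step 3 (the proposed new method). The carbene may be captured at a peroxide oxygen lone pair, leading to ylide formation and O–O cleavage. It may also dimerise faster than it inserts, because 5 cannot serve as solvent, or the sequence may stall after the first insertion. The fallback gives up chiral-pool control and builds both quaternary carbons by the known Lewis-acid alkylation of 3-alkoxy-1,2-dioxolanes through peroxycarbenium ions. It sets out from hydrogen peroxide 3. Condensation with pentane-2,4-dione (CC(=O)CC(C)=O) in water at 0 °C should give 3,5-dimethyl-1,2-dioxolane-3,5-diol F1. Acid-catalysed exchange in MeOH (TsOH) should give the bis-peroxyketal 3,5-dimethoxy-3,5-dimethyl-1,2-dioxolane F2. TiCl4 with 1-ethoxy-1-(trimethylsilyloxy)ethene (C=C(OCC)O[Si](C)(C)C) in CH2Cl2 at −78 °C should then replace both methoxy groups, giving diethyl 2,2'-(3,5-dimethyl-1,2-dioxolane-3,5-diyl)diacetate F3 as a mixture of the cis (meso) and racemic trans isomers. Chromatography on silica to remove the cis isomer, then preparative HPLC on a chiral stationary phase to take the (3R,5R) enantiomer, brings the material back to the route at 8.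

2. Step 8. The basic ylide may deprotonate the aldehyde alpha to the carbonyl, and E1cB loss of the beta-peroxide oxygen would then open the dioxolane before carbonyl addition takes place. The fallback replaces carbonyl olefination by a base-free sp3–sp3 cross-coupling and sets out from 11 and 13. Alcohol 11 is converted with I2, PPh3 and imidazole (CH2Cl2, 0 °C, the phosphine being consumed as Ph3PI2 before 11 is added) into ethyl 2-[(3R,5R)-5-(2-iodoethyl)-3,5-dimethyl-1,2-dioxolan-3-yl]acetate F4. Bromide 13 is converted with Zn dust and LiCl in THF at 50 °C into bromo[4-(1,3-dioxolan-2-yl)butyl]zinc F5. Negishi alkyl–alkyl coupling of the two with PdCl2(3-chloropyridine)(IPr) (IPr = 1,3-bis(2,6-diisopropylphenyl)imidazol-2-ylidene, a divalent palladium precatalyst) and LiBr in THF/N-methylpyrrolidone at rt should give 17 directly. The route is rejoined at 17, and steps 6 to 9 are bypassed.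

3. Step 15. Geometric control at the new C7'=C8' bond may be poor, or the skipped dienyl anion may drift by proton transfer or gamma-attack, which would give triene isomers that cannot be separated from 26. The fallback moves the olefination to the C9'=C10' bond and sets out from 18 and 19. Aldehyde 18 is homologated with Ph3P=CHCHO in toluene at 60 °C to the enal ethyl 2-[(3R,5S)-3,5-dimethyl-5-[(7E)-9-oxonon-7-en-1-yl]-1,2-dioxolan-3-yl]acetate F6. Alcohol 19 is converted by Mitsunobu reaction (1-phenyl-1H-tetrazole-5-thiol, PPh3, diisopropyl azodicarboxylate, THF, 0 °C) into 5-[(3Z)-hex-3-en-1-ylsulfanyl]-1-phenyl-1H-tetrazole F7. Oxidation with 30% H2O2 and catalytic (NH4)6Mo7O24·4H2O in EtOH gives 5-[(3Z)-hex-3-en-1-ylsulfonyl]-1-phenyl-1H-tetrazole F8. Julia–Kocienski olefination (KN(SiMe3)2, 1,2-dimethoxyethane, −60 °C, then F6) should give the (E,E)-diene and rejoin the route at 26.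

**Further compounds**

F1 | step 3 | 3,5-dimethyl-1,2-dioxolane-3,5-diol | CC1(O)CC(C)(O)OO1
F2 | step 3 | 3,5-dimethoxy-3,5-dimethyl-1,2-dioxolane | COC1(C)CC(C)(OC)OO1
F3 | step 3 | diethyl 2,2'-(3,5-dimethyl-1,2-dioxolane-3,5-diyl)diacetate, mixture of cis and racemic trans isomers | CCOC(=O)CC1(C)CC(C)(CC(=O)OCC)OO1
F4 | step 8 | ethyl 2-[(3R,5R)-5-(2-iodoethyl)-3,5-dimethyl-1,2-dioxolan-3-yl]acetate | ICC[C@@]1(C)C[C@](C)(CC(=O)OCC)OO1
F5 | step 8 | bromo[4-(1,3-dioxolan-2-yl)butyl]zinc | Br[Zn]CCCCC1OCCO1
F6 | step 15 | ethyl 2-[(3R,5S)-3,5-dimethyl-5-[(7E)-9-oxonon-7-en-1-yl]-1,2-dioxolan-3-yl]acetate | O=C/C=C/CCCCCC[C@@]1(C)C[C@](C)(CC(=O)OCC)OO1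
F7 | step 15 | 5-[(3Z)-hex-3-en-1-ylsulfanyl]-1-phenyl-1H-tetrazole | CC/C=C\CCSc1nnnn1-c2ccccc2
F8 | step 15 | 5-[(3Z)-hex-3-en-1-ylsulfonyl]-1-phenyl-1H-tetrazole | CC/C=C\CCS(=O)(=O)c1nnnn1-c2ccccc2
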